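**Retrosynthetic overview**
- Target 24 comes from the fully protected diaryl ether 21 by exchanging the benzylic TBS ether for the acetate and then removing two MOM groups.
- Key disconnection: ring A is the benzoate C1 (CO2Me), C2 (OH), C3 (H), C4 (CH3), C5 (H), C6 (O–ring B), with the aryloxy group ortho to the ester. It is cut at C4–C5 and C1–C6 into 2-pyrone 19 (C1–C4 with ester, oxygen and methyl in place) and aryl ethynyl ether 14 (C5, C6 and the ring B oxygen). The forward reaction is an inverse-demand Diels–Alder reaction followed by loss of CO2.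
- 14 comes from phenol 6 through its 1,2-dichlorovinyl ether (trichloroethylene) and n-BuLi. 6 comes from 2-hydroxy-4-methoxybenzaldehyde by MOM protection, Baeyer–Villiger oxidation (CHO becomes the OH para to OMe) and ortho-formylation, which fixes all four ring B substituents.
- 19 comes from dimethyl malonate and diketene (pyrone ring), then MOM ether formation.
- Order of ring formation: ring B is bought (compound 1), the pyrone ring is made in step 8, ring A is made last in step 10.

Key step: step 10

Remark: the target has no stereocentre. The only stereo elements on the way are the (E) double bond of 9–11 and the two bridgehead centres of the transient, racemic adduct 20, and all of them vanish.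

**Route**

Step 1
Reactants: 1 2-hydroxy-4-methoxybenzaldehyde
Product: 2 4-methoxy-2-(methoxymethoxy)benzaldehyde
Conditions: NaH, THF–DMF, 0 °C; MOMCl, 0 °C → rt
Reagents that add atoms: chloromethyl methyl ether (MOMCl), COCCl
Why: Williamson-type O-alkylation of the sodium phenoxide by the reactive α-chloro ether caps the only acidic OH, whose oxygen becomes the C2' oxygen of ring B.

Step 2
Reactants: 2 4-methoxy-2-(methoxymethoxy)benzaldehyde
Product: 4 4-methoxy-2-(methoxymethoxy)phenol, via aryl formate 3 (not isolated)
Conditions: mCPBA, CH2Cl2, 0 °C → rt; aq Na2S2O3/NaHCO3 wash; then K2CO3 (cat.), MeOH, rt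
Reagents that add atoms: 3-chloroperoxybenzoic acid (mCPBA), OOC(=O)c1cccc(Cl)c1
Why: Baeyer–Villiger oxidation of a benzaldehyde with ortho- and para-alkoxy groups proceeds with aryl migration to the formate, and methanolysis frees a phenol that sits para to the methoxy group with one open ortho position.

Step 3
Reactants: 4 4-methoxy-2-(methoxymethoxy)phenol
Product: 6 2-hydroxy-5-methoxy-3-(methoxymethoxy)benzaldehyde, via salicyl alcohol 5 (not isolated)
Conditions: MgCl2, Et3N, (CH2O)n, MeCN, reflux
Reagents that add atoms: paraformaldehyde (as formaldehyde), C=O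
Why: In the magnesium phenoxide-directed ortho-formylation (Casnati–Skattebøl) formaldehyde is delivered inside the chelate to the only free ortho position, and the benzylic alkoxide is then oxidised by a second formaldehyde through hydride transfer.

Step 4
Reactants: 6 2-hydroxy-5-methoxy-3-(methoxymethoxy)benzaldehyde; 7 trichloroethylene
Product: 9 2-{[(E)-1,2-dichloroethenyl]oxy}-5-methoxy-3-(methoxymethoxy)benzaldehyde, via dichloroacetylene 8 (not isolated)
Conditions: K2CO3, DMF, 70 °C (closed system)
Reagents that add atoms: none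
Why: Base-induced loss of HCl from trichloroethylene gives dichloroacetylene in the flask, and anti addition of the phenoxide across it gives the (E)-1,2-dichlorovinyl aryl ether, the standard first stage of the trichloroethylene route to ynol ethers.

Step 5
Reactants: 9 2-{[(E)-1,2-dichloroethenyl]oxy}-5-methoxy-3-(methoxymethoxy)benzaldehyde
Product: 10 (2-{[(E)-1,2-dichloroethenyl]oxy}-5-methoxy-3-(methoxymethoxy)phenyl)methanol
Conditions: NaBH4, MeOH, 0 °C
Reagents that add atoms: none
Why: Hydride reduction of the aromatic aldehyde, to which the dichlorovinyl ether and the MOM acetal are inert.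

Step 6
Reactants: 10 (2-{[(E)-1,2-dichloroethenyl]oxy}-5-methoxy-3-(methoxymethoxy)phenyl)methanol
Product: 11 tert-butyl[(2-{[(E)-1,2-dichloroethenyl]oxy}-5-methoxy-3-(methoxymethoxy)phenyl)methoxy]dimethylsilane
Conditions: TBSCl, imidazole, CH2Cl2, rt
Reagents that add atoms: tert-butyldimethylsilyl chloride (TBSCl), CC(C)(C)[Si](C)(C)Cl
Why: Imidazole-promoted silylation of the only hydroxyl group gives an ether that tolerates n-BuLi at −78 °C and the heat of step 10, and that fluoride removes later without touching the MOM groups.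

Step 7
Reactants: 11 tert-butyl[(2-{[(E)-1,2-dichloroethenyl]oxy}-5-methoxy-3-(methoxymethoxy)phenyl)methoxy]dimethylsilane
Product: 14 tert-butyl{[2-(ethynyloxy)-5-methoxy-3-(methoxymethoxy)phenyl]methoxy}dimethylsilane, via chloroethynyl ether 12 (not isolated), via lithium acetylide 13 (not isolated)
Conditions: n-BuLi (2.2 equiv), THF, −78 → −40 °C; H2O, −78 °C; basic work-up, filtration through Et3N-deactivated silica, kept cold in toluene
Reagents that add atoms: none
Why: Vinylic deprotonation and β-elimination of LiCl give the chloroalkyne, chlorine–lithium exchange with the second equivalent gives the lithium aryloxyacetylide, and protonation gives the terminal ynol ether, a known sequence for aryl ethynyl ethers.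

Step 8
Reactants: 15 dimethyl malonate; 16 diketene
Product: 18 methyl 4-hydroxy-6-methyl-2-oxo-2H-pyran-3-carboxylate, via acyl malonate 17 (not isolated)
Conditions: NaH, THF, 0 °C; diketene, 0 °C → rt; aq HCl; then toluene, reflux
Reagents that add atoms: none
Why: C-acetoacetylation of sodium dimethyl malonate by diketene gives the acyl malonate, whose methyl ketone enol lactonises onto one malonate ester with loss of methanol to close the 4-hydroxy-2-pyrone and leave the second ester at C3.

Step 9
Reactants: 18 methyl 4-hydroxy-6-methyl-2-oxo-2H-pyran-3-carboxylate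
Product: 19 methyl 4-(methoxymethoxy)-6-methyl-2-oxo-2H-pyran-3-carboxylate
Conditions: MOMCl, iPr2NEt, CH2Cl2, 0 °C
Reagents that add atoms: chloromethyl methyl ether (MOMCl), COCCl
Why: O-alkylation of the strongly acidic vinylogous acid by the hard, oxocarbenium-like electrophile at the C4 oxygen gives the 4-alkoxy-2-pyrone, the usual outcome for 4-hydroxy-2-pyrones with an amine base.

Step 10
Reactants: 19 methyl 4-(methoxymethoxy)-6-methyl-2-oxo-2H-pyran-3-carboxylate; 14 tert-butyl{[2-(ethynyloxy)-5-methoxy-3-(methoxymethoxy)phenyl]methoxy}dimethylsilane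
Product: 21 methyl 2-[2-({[tert-butyl(dimethyl)silyl]oxy}methyl)-4-methoxy-6-(methoxymethoxy)phenoxy]-6-(methoxymethoxy)-4-methylbenzoate, via bicyclic lactone 20 (not isolated)
Conditions: toluene (1 M), 110–130 °C, sealed tube, argon; 19 (2 equiv), BHT (cat.)
Reagents that add atoms: none
Why: This is an inverse-electron-demand Diels–Alder reaction in which the electron-poor diene C3=C4–C5=C6 of pyrone 19 (LUMO lowered by the lactone carbonyl and the C3 ester) adds the electron-rich alkyne of 14 to give the 2-oxabicyclo[2.2.2]octadienone 20, which loses CO2 by retro-[4+2] and is aromatic at once because the dienophile is an alkyne. The closest known reaction type is the cycloaddition of 3-carboalkoxy-2-pyrones with ynamines, alkoxyalkynes and ketene acetals to give benzoates, the aryl ynol ether being a less electron-rich member of the same dienophile class. Ring A is closed by an intermolecular [4+2] that forms C1–C6 and C4–C5 (ring A numbering), followed by the cycloreversion that removes the lactone bridge. No stereocentre remains, since the two bridgehead centres of 20 are lost with CO2. The step needs one regiochemistry, terminal alkyne carbon to pyrone C6 and oxygen-bearing carbon to pyrone C3, and this is secured because the ynol ether has its largest HOMO coefficient on the terminal carbon and the pyrone its largest LUMO coefficient at C6, a position the 4-alkoxy donor does not reach, so the aryloxy group ends up ortho to the ester. Self-condensation of 14 should be held back because both ortho positions of ring B are blocked, no hydrogen is placed for a retro-ene loss of ketene, and the reaction is run concentrated with excess pyrone.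

Step 11
Reactants: 21 methyl 2-[2-({[tert-butyl(dimethyl)silyl]oxy}methyl)-4-methoxy-6-(methoxymethoxy)phenoxy]-6-(methoxymethoxy)-4-methylbenzoate
Product: 22 methyl 2-[2-(hydroxymethyl)-4-methoxy-6-(methoxymethoxy)phenoxy]-6-(methoxymethoxy)-4-methylbenzoate
Conditions: Bu4NF, AcOH, THF, 0 °C → rt
Reagents that add atoms: none
Why: Fluoride cleaves the Si–O bond of the benzylic silyl ether while the acetic acid buffer keeps the freed alkoxide from attacking the neighbouring methyl ester, and aryl MOM ethers are stable to fluoride.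

Step 12
Reactants: 22 methyl 2-[2-(hydroxymethyl)-4-methoxy-6-(methoxymethoxy)phenoxy]-6-(methoxymethoxy)-4-methylbenzoate
Product: 23 methyl 2-[2-(acetoxymethyl)-4-methoxy-6-(methoxymethoxy)phenoxy]-6-(methoxymethoxy)-4-methylbenzoate
Conditions: Ac2O, pyridine, DMAP (cat.), CH2Cl2, 0 °C → rt
Reagents that add atoms: acetic anhydride, CC(=O)OC(C)=O
Why: DMAP-catalysed acylation of the only free hydroxyl group, with both phenols still masked as MOM ethers so that no selectivity problem arises.

Step 13
Reactants: 23 methyl 2-[2-(acetoxymethyl)-4-methoxy-6-(methoxymethoxy)phenoxy]-6-(methoxymethoxy)-4-methylbenzoate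
Product: 24 Betaethrin A, methyl 2-[2-(acetoxymethyl)-6-hydroxy-4-methoxyphenoxy]-6-hydroxy-4-methylbenzoate
Conditions: ZnBr2 (2 equiv), n-PrSH (4 equiv), CH2Cl2, 0 °C → rt
Reagents that add atoms: none
Why: Lewis acid-assisted cleavage of the two aryl methoxymethyl acetals with the thiol as trap for the methoxymethyl cation runs without water or alcohol, so the benzylic acetate and the methyl ester should be kept and the electron-rich ring B should not be alkylated.

**Compound list**

1 | 2-hydroxy-4-methoxybenzaldehyde | COc1ccc(C=O)c(O)c1 | starting material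
2 | 4-methoxy-2-(methoxymethoxy)benzaldehyde | COCOc1cc(OC)ccc1C=O | intermediate
3 | 4-methoxy-2-(methoxymethoxy)phenyl formate | COCOc1cc(OC)ccc1OC=O | intermediate (not isolated)
4 | 4-methoxy-2-(methoxymethoxy)phenol | COCOc1cc(OC)ccc1O | intermediate
5 | 2-(hydroxymethyl)-4-methoxy-6-(methoxymethoxy)phenol (present as its magnesium salt) | COCOc1cc(OC)cc(CO)c1O | intermediate (not isolated)
6 | 2-hydroxy-5-methoxy-3-(methoxymethoxy)benzaldehyde | COCOc1cc(OC)cc(C=O)c1O | intermediate
7 | trichloroethylene | ClC=C(Cl)Cl | starting material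
8 | dichloroacetylene | ClC#CCl | intermediate (not isolated)
9 | 2-{[(E)-1,2-dichloroethenyl]oxy}-5-methoxy-3-(methoxymethoxy)benzaldehyde | COCOc1cc(OC)cc(C=O)c1O/C(Cl)=C\Cl | intermediate
10 | (2-{[(E)-1,2-dichloroethenyl]oxy}-5-methoxy-3-(methoxymethoxy)phenyl)methanol | COCOc1cc(OC)cc(CO)c1O/C(Cl)=C\Cl | intermediate
11 | tert-butyl[(2-{[(E)-1,2-dichloroethenyl]oxy}-5-methoxy-3-(methoxymethoxy)phenyl)methoxy]dimethylsilane | COCOc1cc(OC)cc(CO[Si](C)(C)C(C)(C)C)c1O/C(Cl)=C\Cl | intermediate
12 | tert-butyl({2-[(chloroethynyl)oxy]-5-methoxy-3-(methoxymethoxy)phenyl}methoxy)dimethylsilane | COCOc1cc(OC)cc(CO[Si](C)(C)C(C)(C)C)c1OC#CCl | intermediate (not isolated)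
13 | {[2-({[tert-butyl(dimethyl)silyl]oxy}methyl)-4-methoxy-6-(methoxymethoxy)phenoxy]ethynyl}lithium | COCOc1cc(OC)cc(CO[Si](C)(C)C(C)(C)C)c1OC#C[Li] | intermediate (not isolated)
14 | tert-butyl{[2-(ethynyloxy)-5-methoxy-3-(methoxymethoxy)phenyl]methoxy}dimethylsilane | COCOc1cc(OC)cc(CO[Si](C)(C)C(C)(C)C)c1OC#C | intermediate
15 | dimethyl malonate | COC(=O)CC(=O)OC | starting material
16 | diketene (4-methylideneoxetan-2-one) | C=C1CC(=O)O1 | starting material
17 | dimethyl 2-(3-oxobutanoyl)propanedioate | COC(=O)C(C(=O)OC)C(=O)CC(C)=O | intermediate (not isolated)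
18 | methyl 4-hydroxy-6-methyl-2-oxo-2H-pyran-3-carboxylate | COC(=O)c1c(O)cc(C)oc1=O | intermediate
19 | methyl 4-(methoxymethoxy)-6-methyl-2-oxo-2H-pyran-3-carboxylate | COCOc1cc(C)oc(=O)c1C(=O)OC | intermediate
20 | methyl 5-(aryloxy)-8-(methoxymethoxy)-1-methyl-3-oxo-2-oxabicyclo[2.2.2]octa-5,7-diene-4-carboxylate, aryl = ring B unit of 14 (racemic, one enantiomer drawn) | C[C@]12OC(=O)[C@](C(=O)OC)(C(OCOC)=C1)C(Oc3c(OCOC)cc(OC)cc3CO[Si](C)(C)C(C)(C)C)=C2 | intermediate (not isolated)
21 | methyl 2-[2-({[tert-butyl(dimethyl)silyl]oxy}methyl)-4-methoxy-6-(methoxymethoxy)phenoxy]-6-(methoxymethoxy)-4-methylbenzoate | COC(=O)c1c(OCOC)cc(C)cc1Oc1c(OCOC)cc(OC)cc1CO[Si](C)(C)C(C)(C)C | intermediate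
22 | methyl 2-[2-(hydroxymethyl)-4-methoxy-6-(methoxymethoxy)phenoxy]-6-(methoxymethoxy)-4-methylbenzoate | COC(=O)c1c(OCOC)cc(C)cc1Oc1c(OCOC)cc(OC)cc1CO | intermediate
23 | methyl 2-[2-(acetoxymethyl)-4-methoxy-6-(methoxymethoxy)phenoxy]-6-(methoxymethoxy)-4-methylbenzoate | COC(=O)c1c(OCOC)cc(C)cc1Oc1c(OCOC)cc(OC)cc1COC(C)=O | intermediate
24 | Betaethrin A, methyl 2-[2-(acetoxymethyl)-6-hydroxy-4-methoxyphenoxy]-6-hydroxy-4-methylbenzoate | COC(=O)c1c(O)cc(C)cc1Oc1c(O)cc(OC)cc1COC(C)=O | target

**Step count and risks**

Total step count: 13. Longest linear sequence: 11 steps (steps 1–7, then 10–13).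

Steps most likely to fail:

1. Step 10 (key cycloaddition). The cycloaddition may be too slow because the 4-alkoxy group raises the LUMO of the diene, so that oligomerisation or hydration of the ynol ether wins, or bond formation may begin at the wrong diene terminus. The fallback sets out from 6 and returns at 21, and makes the diaryl ether C–O bond by nucleophilic aromatic substitution instead.
 - Reduction of 6 (NaBH4, MeOH) should give diol 5, and silylation of its primary hydroxyl (TBSCl, imidazole, CH2Cl2, 0 °C) should give 2-({[tert-butyl(dimethyl)silyl]oxy}methyl)-4-methoxy-6-(methoxymethoxy)phenol F1.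
 - Ring A comes from bought 3-fluoro-5-methylphenol F2. Its MOM ether 1-fluoro-3-(methoxymethoxy)-5-methylbenzene F3 (NaH, MOMCl) is lithiated between fluorine and the MOM oxygen and formylated (n-BuLi, THF, −78 °C; DMF) to give 2-fluoro-6-(methoxymethoxy)-4-methylbenzaldehyde F4.
 - The potassium phenoxide of F1 displaces the fluoride ortho to the formyl group (K2CO3, DMF, 100 °C) to give the diaryl ether aldehyde F5.
 - Pinnick oxidation (NaClO2, NaH2PO4, 2-methyl-2-butene, t-BuOH/H2O) gives the diaryl ether carboxylic acid F6, and methylation (MeI, K2CO3, DMF) gives 21.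

2. Step 7 (ynol ether). The terminal ynol ether may be lost during work-up and purification by acid-catalysed hydration to the aryl acetate or by oligomerisation, and surplus n-BuLi may metalate ring B between its two alkoxy groups. The fallback sets out from 11 and returns at 14. The lithium acetylide 13 is generated as before but quenched with Me3SiCl to give the C-silylated ynol ether tert-butyl{[5-methoxy-3-(methoxymethoxy)-2-{[(trimethylsilyl)ethynyl]oxy}phenyl]methoxy}dimethylsilane F7, which lacks the reactive terminus and can be chromatographed and stored. Protodesilylation (K2CO3, MeOH, 0 °C), extraction into toluene and drying deliver 14 as a solution that goes directly into step 10.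

3. Step 9 (MOM ether of the pyrone). The ambident pyronate may be alkylated at the lactone carbonyl oxygen to give the 2-alkoxy-4-pyranone, and the vinylogous acylal may hydrolyse on purification. The fallback sets out from 18 and returns at 21.
 - The C4 oxygen is alkylated under Mitsunobu conditions, which are selective for that oxygen in 4-hydroxy-2-pyrones (BnOH, PPh3, DIAD, THF), to give methyl 4-(benzyloxy)-6-methyl-2-oxo-2H-pyran-3-carboxylate F8.
 - Cycloaddition with 14 as in step 10 should pass through the benzyloxy bicyclic lactone F9 and give the benzyl-protected diaryl ether F10.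
 - Hydrogenolysis (H2, Pd/C, EtOAc) gives the ring A phenol F11, and MOM protection (NaH, MOMCl, DMF) gives 21.

**Further compounds**

F1 | step 10 | 2-({[tert-butyl(dimethyl)silyl]oxy}methyl)-4-methoxy-6-(methoxymethoxy)phenol | COCOc1cc(OC)cc(CO[Si](C)(C)C(C)(C)C)c1O
F2 | step 10 | 3-fluoro-5-methylphenol (bought) | Cc1cc(O)cc(F)c1
F3 | step 10 | 1-fluoro-3-(methoxymethoxy)-5-methylbenzene | COCOc1cc(C)cc(F)c1
F4 | step 10 | 2-fluoro-6-(methoxymethoxy)-4-methylbenzaldehyde | COCOc1cc(C)cc(F)c1C=O
F5 | step 10 | 2-[2-({[tert-butyl(dimethyl)silyl]oxy}methyl)-4-methoxy-6-(methoxymethoxy)phenoxy]-6-(methoxymethoxy)-4-methylbenzaldehyde | O=Cc1c(OCOC)cc(C)cc1Oc1c(OCOC)cc(OC)cc1CO[Si](C)(C)C(C)(C)C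
F6 | step 10 | 2-[2-({[tert-butyl(dimethyl)silyl]oxy}methyl)-4-methoxy-6-(methoxymethoxy)phenoxy]-6-(methoxymethoxy)-4-methylbenzoic acid | OC(=O)c1c(OCOC)cc(C)cc1Oc1c(OCOC)cc(OC)cc1CO[Si](C)(C)C(C)(C)C
F7 | step 7 | tert-butyl{[5-methoxy-3-(methoxymethoxy)-2-{[(trimethylsilyl)ethynyl]oxy}phenyl]methoxy}dimethylsilane | COCOc1cc(OC)cc(CO[Si](C)(C)C(C)(C)C)c1OC#C[Si](C)(C)C
F8 | step 9 | methyl 4-(benzyloxy)-6-methyl-2-oxo-2H-pyran-3-carboxylate | COC(=O)c1c(OCc2ccccc2)cc(C)oc1=O
F9 | step 9 | methyl 5-(aryloxy)-8-(benzyloxy)-1-methyl-3-oxo-2-oxabicyclo[2.2.2]octa-5,7-diene-4-carboxylate, aryl = ring B unit of 14 (racemic, not isolated) | C[C@]12OC(=O)[C@](C(=O)OC)(C(OCc3ccccc3)=C1)C(Oc4c(OCOC)cc(OC)cc4CO[Si](C)(C)C(C)(C)C)=C2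
F10 | step 9 | methyl 2-(benzyloxy)-6-[2-({[tert-butyl(dimethyl)silyl]oxy}methyl)-4-methoxy-6-(methoxymethoxy)phenoxy]-4-methylbenzoate | COC(=O)c1c(OCc2ccccc2)cc(C)cc1Oc1c(OCOC)cc(OC)cc1CO[Si](C)(C)C(C)(C)C
F11 | step 9 | methyl 2-[2-({[tert-butyl(dimethyl)silyl]oxy}methyl)-4-methoxy-6-(methoxymethoxy)phenoxy]-6-hydroxy-4-methylbenzoate | COC(=O)c1c(O)cc(C)cc1Oc1c(OCOC)cc(OC)cc1CO[Si](C)(C)C(C)(C)C
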